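The runs stem from a simulated flask on assumed constants.

I was given 6 questions, and 5 of them were the same question asked of different flasks: how much of the substrate ends as over-reaction product when the first nucleophile goes in at different speeds and temperatures.

1. which flask leads in amount of over-reaction product, in percent of the substrate charged ("all alike" within 1.5 percentage points) (east / south-east / south / north-east / west / all alike)
2. how much over-reaction product is there at the end, in percent of the substrate charged: east
3. how much over-reaction product is there at the end, in percent of the substrate charged: south-east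
4. how much over-reaction product is there at the end, in percent of the substrate charged: south
5. how much over-reaction product is there at the end, in percent of the substrate charged: north-east
6. how much over-reaction product is there at the end, in percent of the substrate charged: west

| setting | larch | maple | ash | cedar | east | south-east | south | north-east | west |
|---|---|---|---|---|---|---|---|---|---|
| substrate | 20 mM | 13 mM | 30 mM | 20 mM | 20 mM | 20 mM | 20 mM | 20 mM | 20 mM |
| first nucleophile | 22 mM | 22 mM | 22 mM | 11 mM | 22.0 mM | 22.0 mM | 22.0 mM (fed, over 10 s) | 22.0 mM (fed, over 1.5 min) | 22.0 mM (fed, over 1.5 min) |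
| solid second nucleophile | 24 mM | 24 mM | 24 mM | 24 mM | 24.0 mM | 24.0 mM | 24.0 mM | 24.0 mM | 24.0 mM |
| temperature | 15 °C | 26 °C | 15 °C | 26 °C | 20 °C |  | 20 °C | 20 °C |  |
| remark | run made earlier | run made earlier | run made earlier | run made earlier | everything together at the start | everything together at the start at −20 °C, warmed to 20 °C at 1.5 min | all else is in the flask from the start; the feed brings no volume worth counting | all else is in the flask from the start; the feed brings no volume worth counting | the addition at −20 °C, then warmed to 20 °C; the feed brings no volume worth counting |
| time |  |  |  |  | 2.0 min | 2.0 min | 2.0 min | 2.0 min | 2.0 min |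

| run | time / s | over-reaction product / % | target / % |
|---|---|---|---|
| larch | 10.0 | 1.9 | 1.1 |
| larch | 12.0 | 1.5 | 1.8 |
| larch | 30.0 | 5.7 | 1.3 |
| larch | 80.0 | 12.6 | 0.7 |
| maple | 15.0 | 14.5 | 2.3 |
| maple | 40.0 | 22.2 | 0 |
| maple | 80.0 | 23.0 | 0 |
| maple | 120 | 25.8 | 0 |
| ash | 10.0 | 2.7 | 1.8 |
| ash | 20.0 | 4.1 | 1.8 |
| ash | 50.0 | 7.8 | 0 |
| ash | 120 | 13.6 | 0.4 |
| cedar | 10.0 | 1.9 | 3.2 |
| cedar | 20.0 | 6.8 | 4.0 |
| cedar | 50.0 | 12.4 | 0.6 |
| cedar | 120 | 13.3 | 0 |

(standard deviation of a reading: 1 percentage point)

- at the start none of the solid second nucleophile is in solution

Maple and cedar level off. Cedar, with half the first nucleophile of maple at the same temperature but with 20 mM of substrate against 13 mM, stood at 13.3 % at its last reading against 25.8 % for maple. So I took the over-reaction product as a share of the substrate turned over (a selectivity) that grows with the level of first nucleophile: share = level / (level + c), where c is the level at which the share stands at 0.5.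

Maple's last reading gave c = 63.3 mM at 26 °C. Ash's last reading gave 140 mM at 15 °C.

Next came the clock. Maple had 14.5 % by 15.0 s, and ash had 7.8 % by 50.0 s. I read these two times as rough half-times of turnover, and their geometric mean gave 27.4 s at 20 °C, so a lifetime of 39.5 s.

With a steady feed, the level the substrate sees is the charge times (lifetime / feed time) times (1 − exp(−feed time / lifetime)). North-east's feed of 1.5 min is 2.28 lifetimes, so the substrate turns over ahead of the charge. That gives 8.67 mM, the first nucleophile averaged over the substrate as it turns over: the level met.

The weak link was ash, whose last reading was still rising. Taking 50.0 s as the half-time of ash, I reckoned that ash had turned 81.1 % at that reading, so I put its plateau nearer 16.8 %. That moves the c of ash from 140 mM to 109 mM, and since 20 °C lies between the temperatures of ash and maple, I took the mean of their two values as my estimate, 86.2 mM. With 95.2 % turned by 2.0 min, I committed to 19.4 % for east and 8.70 % for north-east.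

The forecast put east at 18.5 %, south-east at 11.5 %, south at 18.2 %, north-east at 16.5 % and west at 11.5 %, with east leading; of the feeds it said “Feeding barely changes this, since each portion has the same lifetime”. Its north-east is higher than mine, by 7.8 percentage points.

East led at 18.5 %, south-east gave 10.4 %, west gave 10.3 %, and north-east gave 6.53 %, which is 10 points below the forecast.

    second nucleophile + intermediate → other capture product (k = 17000 L mol⁻¹ s⁻¹, Ea = 12.0 kJ mol⁻¹)
    solid second nucleophile ⇌ second nucleophile, rate k2*(cs2 - [second nucleophile]) while solid is left; crystals form when [second nucleophile] > cs2 (solubility = 6.40 mM, k = 1.50 s⁻¹)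
    substrate ⇌ intermediate (K = 0.0180, k = 0.0330 s⁻¹, Ea = 72.0 kJ mol⁻¹, ΔH = −16.0 kJ mol⁻¹)
    first nucleophile + intermediate → target (k = 1300 L mol⁻¹ s⁻¹, Ea = 42.0 kJ mol⁻¹)
    intermediate → side product (k = 0.0160 s⁻¹, Ea = 84.0 kJ mol⁻¹)
    first nucleophile + target → over-reaction product (k = 8.70 L mol⁻¹ s⁻¹, Ea = 42.0 kJ mol⁻¹)
    (constants at 20 °C)

In north-east the first nucleophile averaged 9.87 mM over the first 1.5 min, from a charge of 22.0 mM. South's feed of 10 s is shorter than the lifetime, so its level met is 19.4 mM. With 86.2 mM and the same turned fraction that gives 17.5 %, and south held 15.9 %.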